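The target is read as epicatechin-(4β→8)-catechin-(4α→8)-catechin whose lower catechin unit carries, on O3, the (1S)-1-hydroxy-6-oxocyclohex-2-ene-1-carbonyl group.

**Strategy.** Everything rests on opening the acyl residue at the isolated cis C2=C3 olefin of its six-membered carbocycle, which sits between the quaternary carbinol C1 and C4H2 and cannot move into conjugation with the C6 ketone. Ring-closing metathesis of an acyclic 2-hydroxy-2-vinyl-3-oxohept-6-enoate, assembled on O3 of silyl-protected (+)-catechin from pent-4-enoyl chloride, Meldrum's acid and acetaldehyde, closes this ring and fixes the olefin in one operation; C1 is set beforehand by oxidation of a chelated dienolate on the face remote from ring B. The resulting ester is the chain end for two Lewis-acid C4–C8 couplings (catechin 4α, then epicatechin 4β), followed by global desilylation.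

Key step: step 6

Assumption: the C4 ethers 13 and 16 are drawn as their 4β isomers and the olefin geometry of 9 is left open; neither matters, because C4 is ionized in the couplings and both olefin isomers of 9 give the same dienolate. TBS = tert-butyldimethylsilyl.

Step 1
Reactants: 1 (+)-catechin
Product: 2 5,7,3',4'-tetra-O-TBS-(+)-catechin (3-OH free)
Conditions: TBSCl (4.4 equiv), imidazole, DMF, 0 °C to rt
Reagents that add atoms: tert-butyldimethylsilyl chloride, CC(C)(C)[Si](C)(C)Cl
Why: Phenolic hydroxyls are silylated much faster than the hindered secondary 3-OH, so the four phenols should be capped and O3 left free for acylation (selective O-silylation; no stereocentre touched).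

Step 2
Reactants: 3 Meldrum's acid; 4 pent-4-enoyl chloride
Product: 5 5-(1-hydroxypent-4-en-1-ylidene)-2,2-dimethyl-1,3-dioxane-4,6-dione
Conditions: pyridine (2 equiv), CH2Cl2, 0 °C to rt
Reagents that add atoms: none
Why: C-acylation of the acidic methylene of Meldrum's acid by the acid chloride gives the enolized acyl derivative, the standard precursor of an acylketene.

Step 3
Reactants: 2 5,7,3',4'-tetra-O-TBS-(+)-catechin; 5 acyl Meldrum's acid
Product: 7 tetra-O-TBS-(+)-catechin-3-yl 3-oxohept-6-enoate, via pent-4-enoylketene 6 (not isolated)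
Conditions: 5 (1.5 equiv), toluene, 90 °C
Reagents that add atoms: none
Why: Thermal retro-[4+2] fragmentation of 5 releases acetone and CO2 and gives acylketene 6, which is trapped by the only free hydroxyl of 2 under neutral conditions (acylketene acylation; the C3–O bond is not broken, so C3 keeps its configuration).

Step 4
Reactants: 7 tetra-O-TBS-(+)-catechin-3-yl 3-oxohept-6-enoate; 8 acetaldehyde
Product: 9 tetra-O-TBS-(+)-catechin-3-yl 2-ethylidene-3-oxohept-6-enoate (E/Z mixture)
Conditions: MeCHO (5 equiv), piperidine (0.1 equiv), AcOH (0.1 equiv), 4 Å MS, CH2Cl2, 0 °C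
Reagents that add atoms: none
Why: Knoevenagel condensation of the active methylene with excess acetaldehyde installs the two-carbon unit as an ethylidene group, whose methyl group becomes the terminal olefin carbon in step 5; the olefin geometry is immaterial.

Step 5
Reactants: 9 tetra-O-TBS-(+)-catechin-3-yl 2-ethylidene-3-oxohept-6-enoate
Product: 11 tetra-O-TBS-(+)-catechin-3-yl (2S)-2-ethenyl-2-hydroxy-3-oxohept-6-enoate, via potassium dienolate 10 (not isolated)
Conditions: KN(SiMe3)2 (1.1 equiv), THF, −78 °C; 2-(phenylsulfonyl)-3-phenyloxaziridine, −78 °C; AcOH quench at −78 °C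
Reagents that add atoms: 2-(phenylsulfonyl)-3-phenyloxaziridine, O=S(=O)(c1ccccc1)N1OC1c1ccccc1
Why: γ-Deprotonation gives the doubly stabilized, potassium-chelated dienolate 10, which should take up oxygen at its α-carbon (Davis oxidation of an extended enolate, deconjugative) to give the vinyl-bearing tertiary carbinol; with the carbinol C–H eclipsing the ester C=O, the silyloxylated ring B on C2 lies gauche to O3 over one face of the U-shaped enolate, as the aryl group does in trans-2-arylcycloalkyl ester auxiliaries, so oxygen should arrive on the open face and set C1 as (S), the C1 epimer being a diastereomer that chromatography should remove.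

Step 6
Reactants: 11 tetra-O-TBS-(+)-catechin-3-yl (2S)-2-ethenyl-2-hydroxy-3-oxohept-6-enoate
Product: 12 tetra-O-TBS-(+)-catechin-3-yl (1S)-1-hydroxy-6-oxocyclohex-2-ene-1-carboxylate
Conditions: second-generation Grubbs catalyst RuCl2(=CHPh)(H2IMes)(PCy3) (5 mol%), CH2Cl2 (0.01 M), 40 °C
Reagents that add atoms: none
Why: The ruthenium benzylidene should load onto the unhindered but-3-enyl terminus; the resulting alkylidene then undergoes [2+2] cycloaddition with the vinyl group on C1 and cycloreversion (Chauvin mechanism), expelling ethylene and forming the C2=C3 bond. The closest known reaction type is ring-closing metathesis of 1,7-dienes carrying a free tertiary allylic alcohol, which is tolerated and often accelerating. The one ring formed, the six-membered carbocycle of the acyl unit, is closed between the two terminal olefins, loss of C2H4 makes the closure irreversible, and the ring size enforces the cis olefin. No stereocentre is created; C1, set in step 5, has no α-hydrogen and cannot epimerize, and for the same reason the β,γ-olefin cannot slip into conjugation with the ketone. The step needs cyclization over intermolecular cross-metathesis, which the favourable six-membered closure and dilution secure; the substrate offers no third olefin, and aryl silyl ethers, ketone and ester are inert to the catalyst.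

Step 7
Reactants: 2 5,7,3',4'-tetra-O-TBS-(+)-catechin
Product: 13 5,7,3',4'-tetra-O-TBS-4β-(2-ethoxyethoxy)-(+)-catechin
Conditions: DDQ (2 equiv), 2-ethoxyethanol (5 equiv), CH2Cl2, rt
Reagents that add atoms: 2-ethoxyethanol, CCOCCO
Why: DDQ abstracts hydride from the benzylic C4, which is activated by the 5,7-dioxygenated ring A, and the cation is trapped by the alcohol on the face opposite the 2-aryl group (benzylic C–H oxidation); the configuration of C4 is lost again in step 10.

Step 8
Reactants: 14 (−)-epicatechin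
Product: 15 5,7,3',4'-tetra-O-TBS-(−)-epicatechin (3-OH free)
Conditions: TBSCl (4.4 equiv), imidazole, DMF, 0 °C to rt
Reagents that add atoms: tert-butyldimethylsilyl chloride, CC(C)(C)[Si](C)(C)Cl
Why: Selective O-silylation of the four phenols as in step 1; no stereocentre touched.

Step 9
Reactants: 15 5,7,3',4'-tetra-O-TBS-(−)-epicatechin
Product: 16 5,7,3',4'-tetra-O-TBS-4β-(2-ethoxyethoxy)-(−)-epicatechin
Conditions: DDQ (2 equiv), 2-ethoxyethanol (5 equiv), CH2Cl2, rt
Reagents that add atoms: 2-ethoxyethanol, CCOCCO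
Why: Benzylic oxidation as in step 7; the 2-aryl and 3-OH groups both lie on the α face, so the alcohol should add from the β face.

Step 10
Reactants: 12 protected catechin ester; 13 catechin C4 ether
Product: 17 octa-O-TBS catechin-(4α→8)-catechin carrying the (1S)-1-hydroxy-6-oxocyclohex-2-ene-1-carbonyl group on O3 of the lower unit
Conditions: 12 (1.5 equiv, excess recovered), TMSOTf (0.2 equiv), CH2Cl2, −78 °C; Et3N quench
Reagents that add atoms: none
Why: TMSOTf ionizes the C4 ether of 13 to a benzylic cation stabilized by ring A, which is captured by C8 of 12 in a Friedel–Crafts alkylation (C6 is flanked by two silyloxy groups), and axial attack anti to the 3-OH of the 2,3-trans cation should give the 3,4-trans (4α) bond.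

Step 11
Reactants: 17 protected dimer; 16 epicatechin C4 ether
Product: 18 dodeca-O-TBS epicatechin-(4β→8)-catechin-(4α→8)-catechin carrying the acyl group on O3 of the lowest unit
Conditions: 16 (1.0 equiv), TMSOTf (0.2 equiv), CH2Cl2, −78 °C; Et3N quench
Reagents that add atoms: none
Why: The same activation of 16 gives the epicatechin C4 cation, which should be captured by C8 of the upper unit of 17 (the only nucleophilic position not flanked by two silyloxy groups) from the β face, opposite both the 2-aryl and the 3-OH group, giving the 4β→8 bond (Friedel–Crafts alkylation).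

Step 12
Reactants: 18 protected trimer
Product: 19 CNP0159807.2
Conditions: Et3N·3HF (excess), THF–MeCN, rt, argon; Sephadex LH-20
Reagents that add atoms: none
Why: The mildly acidic fluoride source should cleave all twelve aryl silyl ethers while sparing the base-labile α-hydroxy-β-keto ester, the olefin and the acid-sensitive interflavan bonds; no stereocentre is affected.

**Compound list**

1 | (+)-catechin, (2R,3S) | O[C@H]1Cc2c(O)cc(O)cc2O[C@@H]1c1ccc(O)c(O)c1 | starting material
2 | 5,7,3',4'-tetra-O-TBS-(+)-catechin (3-OH free) | O[C@H]1Cc2c(O[Si](C)(C)C(C)(C)C)cc(O[Si](C)(C)C(C)(C)C)cc2O[C@@H]1c1ccc(O[Si](C)(C)C(C)(C)C)c(O[Si](C)(C)C(C)(C)C)c1 | intermediate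
3 | Meldrum's acid (2,2-dimethyl-1,3-dioxane-4,6-dione) | CC1(C)OC(=O)CC(=O)O1 | starting material
4 | pent-4-enoyl chloride | C=CCCC(=O)Cl | starting material
5 | 5-(1-hydroxypent-4-en-1-ylidene)-2,2-dimethyl-1,3-dioxane-4,6-dione | C=CCCC(O)=C1C(=O)OC(C)(C)OC1=O | intermediate
6 | pent-4-enoylketene (not isolated) | C=CCCC(=O)C=C=O | intermediate
7 | tetra-O-TBS-(+)-catechin-3-yl 3-oxohept-6-enoate | C=CCCC(=O)CC(=O)O[C@H]1Cc2c(O[Si](C)(C)C(C)(C)C)cc(O[Si](C)(C)C(C)(C)C)cc2O[C@@H]1c1ccc(O[Si](C)(C)C(C)(C)C)c(O[Si](C)(C)C(C)(C)C)c1 | intermediate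
8 | acetaldehyde | CC=O | starting material
9 | tetra-O-TBS-(+)-catechin-3-yl 2-ethylidene-3-oxohept-6-enoate (E/Z mixture) | C=CCCC(=O)C(=CC)C(=O)O[C@H]1Cc2c(O[Si](C)(C)C(C)(C)C)cc(O[Si](C)(C)C(C)(C)C)cc2O[C@@H]1c1ccc(O[Si](C)(C)C(C)(C)C)c(O[Si](C)(C)C(C)(C)C)c1 | intermediate
10 | potassium dienolate of 9 (not isolated) | [K+].C=CCCC([O-])=C(C=C)C(=O)O[C@H]1Cc2c(O[Si](C)(C)C(C)(C)C)cc(O[Si](C)(C)C(C)(C)C)cc2O[C@@H]1c1ccc(O[Si](C)(C)C(C)(C)C)c(O[Si](C)(C)C(C)(C)C)c1 | intermediate
11 | tetra-O-TBS-(+)-catechin-3-yl (2S)-2-ethenyl-2-hydroxy-3-oxohept-6-enoate | C=CCCC(=O)[C@@](O)(C=C)C(=O)O[C@H]1Cc2c(O[Si](C)(C)C(C)(C)C)cc(O[Si](C)(C)C(C)(C)C)cc2O[C@@H]1c1ccc(O[Si](C)(C)C(C)(C)C)c(O[Si](C)(C)C(C)(C)C)c1 | intermediate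
12 | tetra-O-TBS-(+)-catechin-3-yl (1S)-1-hydroxy-6-oxocyclohex-2-ene-1-carboxylate | O=C1CCC=C[C@@]1(O)C(=O)O[C@H]1Cc2c(O[Si](C)(C)C(C)(C)C)cc(O[Si](C)(C)C(C)(C)C)cc2O[C@@H]1c1ccc(O[Si](C)(C)C(C)(C)C)c(O[Si](C)(C)C(C)(C)C)c1 | intermediate
13 | 5,7,3',4'-tetra-O-TBS-4β-(2-ethoxyethoxy)-(+)-catechin (2,3-trans-3,4-cis, 3-OH free) | O[C@H]1[C@@H](OCCOCC)c2c(O[Si](C)(C)C(C)(C)C)cc(O[Si](C)(C)C(C)(C)C)cc2O[C@@H]1c1ccc(O[Si](C)(C)C(C)(C)C)c(O[Si](C)(C)C(C)(C)C)c1 | intermediate
14 | (−)-epicatechin, (2R,3R) | O[C@@H]1Cc2c(O)cc(O)cc2O[C@@H]1c1ccc(O)c(O)c1 | starting material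
15 | 5,7,3',4'-tetra-O-TBS-(−)-epicatechin (3-OH free) | O[C@@H]1Cc2c(O[Si](C)(C)C(C)(C)C)cc(O[Si](C)(C)C(C)(C)C)cc2O[C@@H]1c1ccc(O[Si](C)(C)C(C)(C)C)c(O[Si](C)(C)C(C)(C)C)c1 | intermediate
16 | 5,7,3',4'-tetra-O-TBS-4β-(2-ethoxyethoxy)-(−)-epicatechin (2,3-cis-3,4-trans, 3-OH free) | O[C@@H]1[C@@H](OCCOCC)c2c(O[Si](C)(C)C(C)(C)C)cc(O[Si](C)(C)C(C)(C)C)cc2O[C@@H]1c1ccc(O[Si](C)(C)C(C)(C)C)c(O[Si](C)(C)C(C)(C)C)c1 | intermediate
17 | octa-O-TBS catechin-(4α→8)-catechin, lower unit 3-O-[(1S)-1-hydroxy-6-oxocyclohex-2-ene-1-carbonyl], upper 3-OH free | O=C1CCC=C[C@@]1(O)C(=O)O[C@H]1Cc2c(O[Si](C)(C)C(C)(C)C)cc(O[Si](C)(C)C(C)(C)C)c([C@@H]3c4c(O[Si](C)(C)C(C)(C)C)cc(O[Si](C)(C)C(C)(C)C)cc4O[C@H](c4ccc(O[Si](C)(C)C(C)(C)C)c(O[Si](C)(C)C(C)(C)C)c4)[C@H]3O)c2O[C@@H]1c1ccc(O[Si](C)(C)C(C)(C)C)c(O[Si](C)(C)C(C)(C)C)c1 | intermediate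
18 | dodeca-O-TBS epicatechin-(4β→8)-catechin-(4α→8)-catechin, lowest unit 3-O-[(1S)-1-hydroxy-6-oxocyclohex-2-ene-1-carbonyl], upper two 3-OH free | O=C1CCC=C[C@@]1(O)C(=O)O[C@H]1Cc2c(O[Si](C)(C)C(C)(C)C)cc(O[Si](C)(C)C(C)(C)C)c([C@@H]3c4c(O[Si](C)(C)C(C)(C)C)cc(O[Si](C)(C)C(C)(C)C)c([C@H]5c6c(O[Si](C)(C)C(C)(C)C)cc(O[Si](C)(C)C(C)(C)C)cc6O[C@H](c6ccc(O[Si](C)(C)C(C)(C)C)c(O[Si](C)(C)C(C)(C)C)c6)[C@@H]5O)c4O[C@H](c4ccc(O[Si](C)(C)C(C)(C)C)c(O[Si](C)(C)C(C)(C)C)c4)[C@H]3O)c2O[C@@H]1c1ccc(O[Si](C)(C)C(C)(C)C)c(O[Si](C)(C)C(C)(C)C)c1 | intermediate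
19 | CNP0159807.2: epicatechin-(4β→8)-catechin-(4α→8)-catechin 3-O-[(1S)-1-hydroxy-6-oxocyclohex-2-ene-1-carboxylate] on the lowest unit | O=C1CCC=C[C@@]1(O)C(=O)O[C@H]1Cc2c(O)cc(O)c([C@@H]3c4c(O)cc(O)c([C@H]5c6c(O)cc(O)cc6O[C@H](c6ccc(O)c(O)c6)[C@@H]5O)c4O[C@H](c4ccc(O)c(O)c4)[C@H]3O)c2O[C@@H]1c1ccc(O)c(O)c1 | target

**Totals.** Total step count: 12. Longest linear sequence: 8 steps (1, 3, 4, 5, 6, 10, 11, 12).

**Steps most likely to fail**

1. Step 5. Facial selectivity at C1 may be poor, and oxygen may also be delivered to the γ-carbon of the dienolate. The fallback sets out from 2 and comes back at 12; it closes the ring first and hydroxylates a rigid cyclic enolate under catalyst control. Acylation of 2 with crotonyl chloride (pyridine, DMAP, CH2Cl2) would give the crotonate F1. Its lithium dienolate (LiN(iPr)2, HMPA, THF, −78 °C) should add pent-4-enal at the α-carbon to give the α-vinyl-β-hydroxy ester F2, a diastereomer mixture whose two new centres are erased later. Ring-closing metathesis with the catalyst of step 6 closes the same C2=C3 bond and gives the cyclohexenol ester F3. Dess–Martin oxidation gives the enolized cyclic β-keto ester F4. Enantioselective α-hydroxylation of this cyclic β-keto ester (dihydroquinidine or dihydroquinine as catalyst, whichever delivers the drawn configuration at C1; cumene hydroperoxide, toluene) would then give 12.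

2. Step 10. Self-condensation of the electrophile may outrun attack by the hindered, silylated ring A of the nucleophile. The fallback sets out from 12 and 13 and comes back at 17; it uses a free phenolic nucleophile. Desilylation of 12 (Et3N·3HF, THF) would give the free phenolic catechin ester F5, whose unprotected phloroglucinol-type ring A is a far stronger nucleophile. Coupling of F5 (excess) with 13 (BF3·OEt2, THF–CH2Cl2, 0 °C) should give the half-protected dimer F6. Re-silylation of its four phenols (TBSCl, imidazole, DMF) returns to 17.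

3. Step 11. Attack may occur at the wrong nucleophilic position of the dimer, and the chain may be extended further to tetramers.

**Further compounds**

F1 | step 5 | tetra-O-TBS-(+)-catechin-3-yl (E)-but-2-enoate | C/C=C/C(=O)O[C@H]1Cc2c(O[Si](C)(C)C(C)(C)C)cc(O[Si](C)(C)C(C)(C)C)cc2O[C@@H]1c1ccc(O[Si](C)(C)C(C)(C)C)c(O[Si](C)(C)C(C)(C)C)c1
F2 | step 5 | tetra-O-TBS-(+)-catechin-3-yl 2-ethenyl-3-hydroxyhept-6-enoate (diastereomer mixture at the two new centres) | C=CCCC(O)C(C=C)C(=O)O[C@H]1Cc2c(O[Si](C)(C)C(C)(C)C)cc(O[Si](C)(C)C(C)(C)C)cc2O[C@@H]1c1ccc(O[Si](C)(C)C(C)(C)C)c(O[Si](C)(C)C(C)(C)C)c1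
F3 | step 5 | tetra-O-TBS-(+)-catechin-3-yl 6-hydroxycyclohex-2-ene-1-carboxylate (diastereomer mixture) | OC1CCC=CC1C(=O)O[C@H]1Cc2c(O[Si](C)(C)C(C)(C)C)cc(O[Si](C)(C)C(C)(C)C)cc2O[C@@H]1c1ccc(O[Si](C)(C)C(C)(C)C)c(O[Si](C)(C)C(C)(C)C)c1
F4 | step 5 | tetra-O-TBS-(+)-catechin-3-yl 6-oxocyclohex-2-ene-1-carboxylate (keto form shown, enolized) | O=C1CCC=CC1C(=O)O[C@H]1Cc2c(O[Si](C)(C)C(C)(C)C)cc(O[Si](C)(C)C(C)(C)C)cc2O[C@@H]1c1ccc(O[Si](C)(C)C(C)(C)C)c(O[Si](C)(C)C(C)(C)C)c1
F5 | step 10 | (+)-catechin-3-yl (1S)-1-hydroxy-6-oxocyclohex-2-ene-1-carboxylate (free phenols) | O=C1CCC=C[C@@]1(O)C(=O)O[C@H]1Cc2c(O)cc(O)cc2O[C@@H]1c1ccc(O)c(O)c1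
F6 | step 10 | catechin-(4α→8)-catechin with the upper unit tetra-O-TBS and the lower unit free phenolic and 3-O-acylated | O=C1CCC=C[C@@]1(O)C(=O)O[C@H]1Cc2c(O)cc(O)c([C@@H]3c4c(O[Si](C)(C)C(C)(C)C)cc(O[Si](C)(C)C(C)(C)C)cc4O[C@H](c4ccc(O[Si](C)(C)C(C)(C)C)c(O[Si](C)(C)C(C)(C)C)c4)[C@H]3O)c2O[C@@H]1c1ccc(O)c(O)c1
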